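Over 150 min the reciprocal of Sub climbs nearly straight in Monday's, Friday's and Tuesday's runs.

| setting | Monday's | Friday's | Tuesday's | Wednesday's |
|---|---|---|---|---|
| Sub | 80.0 mM | 40.0 mM | 160 mM | 80.0 mM |
| Cat | 1.60 mM | 1.60 mM | 1.60 mM | 1.60 mM |
| Prd |  |  |  | 24.0 mM |
| time |  |  |  | 150 min |

| run | time / min | [Sub] / mM |
|---|---|---|
| Monday's run | 19 | 61.7 |
| Monday's run | 38 | 50.1 |
| Monday's run | 56 | 42.8 |
| Monday's run | 75 | 36.3 |
| Monday's run | 94 | 32.1 |
| Monday's run | 110 | 30.2 |
| Monday's run | 130 | 26.9 |
| Monday's run | 150 | 24.9 |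
| Friday's run | 19 | 32.9 |
| Friday's run | 38 | 28.3 |
| Friday's run | 56 | 24.4 |
| Friday's run | 75 | 21.0 |
| Friday's run | 94 | 19.8 |
| Friday's run | 110 | 18.4 |
| Friday's run | 130 | 16.8 |
| Friday's run | 150 | 15.5 |
| Tuesday's run | 19 | 109.1 |
| Tuesday's run | 38 | 80.6 |
| Tuesday's run | 56 | 64.4 |
| Tuesday's run | 75 | 54.0 |
| Tuesday's run | 94 | 46.4 |
| Tuesday's run | 110 | 41.9 |
| Tuesday's run | 130 | 37.5 |
| Tuesday's run | 150 | 34.1 |

(readings scatter by 0.4 mM)

- Overall: Sub -> Prd, with Cat as catalyst.
- Constant volume, constant temperature.
- The analysis sees a species whether free or bound.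
- An order is taken over about fifteen percent of the charge, up and down.

- apparent order in [Sub] of the starting rate, round the charge of the Monday's run (the rate where two percent of its Sub have turned into Prd) (one fixed amount of Prd, the same in the runs compared)
- Sub in the Wednesday's run at 150 min, as a share of the Sub charged

*Does the fall of Sub measure Prd?* Not by itself. A loss that follows the square of Sub gives the same reciprocal slope at any charge. A catalysed loss of steadier rate adds that rate over the square of Sub, so it fades at high Sub. The whole-run slope is steeper on Friday, at the lowest charge, than on Monday or Tuesday.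

*What do you read from that?* A floor: the reciprocal slope late in Tuesday's run, 0.139 M⁻¹ min⁻¹. I read it as the uncatalysed background reaction. I count what stands above it as catalysed loss, and so Prd.

*And the order?* Over the first readings, the rate above the floor is 0.278 mM min⁻¹ on Monday and 0.191 mM min⁻¹ on Friday. That gives my order, 0.541.

*Monday's Prd?* The excess reciprocal at the end is 6.84 M⁻¹. Multiplied by the square of Sub at 38 min, it gives 17.2 mM. I take the mean Prd over that run as 8.58 mM.

*Your weak spot?* An assumption: the excess shrinks in step with the Prd present. Monday's fall near 36.3 mM is slower than Friday's first fall, which fits it but doesn't prove it.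

*Wednesday, then?* With the charged Prd, the excess is 2.45 M⁻¹, and that makes 7.74 mM more Prd. Put back, the mean Prd over that run is 27.9 mM. The second round gives 28.2 mM, or 35.3% of the charge.

The forecast says 33% (30.5% to 37%) and an order of 1.6 (1.35 to 1.85), noting that “the time-course looks second order”; both of its numbers differ from mine.

Wednesday's flask gives 36.3%, and the order is 0.74.

    Cat + Sub ⇌ Cat.Sub, settled at all times (5.050 M⁻¹)
    Cat.Sub → Prd + Cat (0.7740 min⁻¹)
    2 Sub → Q (0.06480 M⁻¹ min⁻¹)
    Cat + Prd → E + Prd (1.446 M⁻¹ min⁻¹)

At the same amount of Prd made, Tuesday's rate of Prd formation is 0.53 mM min⁻¹ against Monday's 0.34 mM min⁻¹. Wednesday's reciprocal stands 1.13 M⁻¹ above the floor, against 6.84 M⁻¹ for Monday. On Friday, the same floor leaves an excess of 12.2 M⁻¹ at 75 min. With the square of Sub read at 38 min, that reckons at 9.78 mM of Prd, and Friday's Prd stood at 10.0 mM at 74.8 min.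

Readings and results were generated by integration with made-up constants; the scatter is artificial.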